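**Plan**

- Target numbering: ring C1 (side chain), C2 (OAc), C3 (OH), C4 (Me), C5 (OH), C6 (H); C7 is the methylidene-bearing carbon, C8 the carbinol carbon. The ring is a C2/C5 hydroquinone whose two oxygens are already told apart (acetate versus free OH), with O on C3 and Me on C4. A 4-acyloxy-4-alkenyl-3-alkoxy-2-methylcyclobutenone delivers exactly this pattern on ring expansion.
- Retrosynthetic cuts, in order: the C3 O–isopropyl bond; the benzene ring at C5–C6, back to a squarate-derived cyclobutenone; the angelate ester C–O bond; the bond from the cyclobutenone carbon (future C2) to the diene carbon (future C1); the C7–C8 bond (dienyl anion plus aldehyde).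
- Forward: 2,3-bis(trimethylstannyl)butadiene and 4-methylpent-3-enal give the dienyl carbinol, which is oxidised, reduced enantioselectively and silylated. Sn/Li exchange and addition to 3-isopropoxy-4-methylcyclobutenedione follow, with acetate trapping. The silyl ether is exchanged for the angelate, the only ring (the benzene) is closed thermally, and BCl3 frees the C3 hydroxyl.
- Stereochemistry: C8 (S) comes from CBS reduction of the dienyl ketone with the (R)-oxazaborolidine. The Z-alkene of the ester is bought with angelic acid and kept by an esterification without nucleophilic catalyst. The ring stereocentre of the cyclobutenone is uncontrolled and is erased on aromatisation.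

Key step: step 11

Remarks on the chemistry: the acetate-bearing ring carbon of the cyclobutenones forms as both epimers, which are carried on together because that centre becomes sp2 in the ring expansion. The carbinol is carried as a TBS ether (resistant to 1,4 O→C silyl migration in the vinyllithium). It is exchanged for the angelate before the arene exists, so that a free side-chain hydroxyl never sits next to the aryl acetate, which would invite acetyl migration.

**Route**

Step 1
Reactants: 1 1,4-dichlorobut-2-yne
Product: 3 2,3-bis(trimethylstannyl)buta-1,3-diene, via chloromethylallene 2 (not isolated)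
Conditions: Me3SnLi (from Me3SnCl, Li), THF, −78 °C to rt
Reagents that add atoms: trimethylstannyllithium, C[Sn](C)(C)[Li] (made in the flask from chlorotrimethylstannane, C[Sn](C)(C)Cl, and lithium)
Why: Two successive SN2′ displacements by the stannyl anion (propargylic chloride to allene 2, then allenylmethyl chloride to the diene) are the established entry to this doubly metallated butadiene.

Step 2
Reactants: 4 4-methylpent-3-en-1-ol
Product: 5 4-methylpent-3-enal
Conditions: Dess–Martin periodinane, pyridine, CH2Cl2, 0 °C to rt; solvent exchanged to THF, used at once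
Reagents that add atoms: none
Why: Buffered Dess–Martin oxidation of a primary homoallylic alcohol should stop at the β,γ-unsaturated aldehyde without moving the alkene into conjugation.

Step 3
Reactants: 3 2,3-bis(trimethylstannyl)buta-1,3-diene; 5 4-methylpent-3-enal
Product: 8 rac-7-methyl-3-methylidene-2-(trimethylstannyl)octa-1,6-dien-4-ol, via dienyllithium 6 (not isolated), via lithium alkoxide 7 (not isolated)
Conditions: MeLi (1.0 equiv), THF, −78 °C; then 5, −78 °C; H2O
Reagents that add atoms: none
Why: Tin–lithium exchange with one equivalent of MeLi should stop after one stannyl group, and the vinyllithium should undergo 1,2-addition to the aldehyde faster than enolisation at −78 °C; the carbinol forms racemic and is corrected in steps 4 and 5.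

Step 4
Reactants: 8 rac-7-methyl-3-methylidene-2-(trimethylstannyl)octa-1,6-dien-4-ol
Product: 9 7-methyl-3-methylidene-2-(trimethylstannyl)octa-1,6-dien-4-one
Conditions: Dess–Martin periodinane, pyridine, CH2Cl2, 0 °C; kept cold, used at once
Reagents that add atoms: none
Why: Dess–Martin oxidation of a secondary allylic alcohol tolerates the vinylstannane and the skipped alkene, and immediate use of the cross-conjugated dienone should forestall Diels–Alder self-dimerisation and migration of the β,γ-alkene.

Step 5
Reactants: 9 7-methyl-3-methylidene-2-(trimethylstannyl)octa-1,6-dien-4-one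
Product: 11 (4S)-7-methyl-3-methylidene-2-(trimethylstannyl)octa-1,6-dien-4-ol, via borate ester 10 (not isolated)
Conditions: (R)-Me-CBS oxazaborolidine [(3aR)-1-methyl-3,3-diphenyltetrahydro-1H,3H-pyrrolo[1,2-c][1,3,2]oxazaborole] (20 mol %), catecholborane, toluene, −78 °C; aqueous work-up
Reagents that add atoms: none
Why: In this CBS reduction the α-branched dienyl group is the large substituent and the CH2 chain the small one, so the (R)-catalyst should deliver hydride to the face giving the (S)-carbinol (the mirror of acetophenone to (R)-alcohol with the (S)-catalyst), and catecholborane at −78 °C leaves the alkenes and the C–Sn bond alone.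

Step 6
Reactants: 11 (4S)-7-methyl-3-methylidene-2-(trimethylstannyl)octa-1,6-dien-4-ol
Product: 12 tert-butyl(dimethyl){[(4S)-7-methyl-3-methylidene-2-(trimethylstannyl)octa-1,6-dien-4-yl]oxy}silane
Conditions: TBSCl, imidazole, DMF, rt
Reagents that add atoms: tert-butyldimethylsilyl chloride, CC(C)(C)[Si](C)(C)Cl
Why: Imidazole-promoted silylation of a secondary alcohol is routine, and TBS is chosen because it resists retro-Brook silyl migration in the vinyllithium of step 8.

Step 7
Reactants: 13 diisopropyl squarate
Product: 16 3-isopropoxy-4-methylcyclobut-3-ene-1,2-dione, via lithium alkoxide 14 (not isolated), via trifluoroacetate 15 (not isolated)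
Conditions: MeLi, THF, −78 °C; (CF3CO)2O, −78 °C; H2O, rt
Reagents that add atoms: methyllithium, [Li]C; water, O
Why: 1,2-Addition of MeLi to one carbonyl of the symmetrical squarate, O-trifluoroacetylation and hydrolytic allylic transposition with loss of isopropanol is the standard preparation of 3-alkoxy-4-alkylcyclobutenediones.

Step 8
Reactants: 12 tert-butyl(dimethyl){[(4S)-7-methyl-3-methylidene-2-(trimethylstannyl)octa-1,6-dien-4-yl]oxy}silane; 16 3-isopropoxy-4-methylcyclobut-3-ene-1,2-dione
Product: 19 1-[(4S)-4-{[tert-butyl(dimethyl)silyl]oxy}-7-methyl-3-methylideneocta-1,6-dien-2-yl]-2-isopropoxy-3-methyl-4-oxocyclobut-2-en-1-yl acetate (both epimers at the ring carbon), via dienyllithium 17 (not isolated), via lithium alkoxide 18 (not isolated)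
Conditions: MeLi, THF, −78 °C; 16, −78 °C; Ac2O, −78 to 0 °C
Reagents that add atoms: acetic anhydride, CC(=O)OC(C)=O
Why: After tin–lithium exchange the vinyllithium should undergo 1,2-addition to the more electrophilic carbonyl of 16 (the one next to the isopropoxy-bearing carbon; the other is deactivated as a vinylogous ester), and O-acylation of the tertiary lithium alkoxide by Ac2O fixes the acetate before warming; the new ring stereocentre is uncontrolled and irrelevant.

Step 9
Reactants: 19 1-[(4S)-4-{[tert-butyl(dimethyl)silyl]oxy}-7-methyl-3-methylideneocta-1,6-dien-2-yl]-2-isopropoxy-3-methyl-4-oxocyclobut-2-en-1-yl acetate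
Product: 20 1-[(4S)-4-hydroxy-7-methyl-3-methylideneocta-1,6-dien-2-yl]-2-isopropoxy-3-methyl-4-oxocyclobut-2-en-1-yl acetate
Conditions: HF·pyridine, pyridine, THF, 0 °C to rt
Reagents that add atoms: none
Why: Buffered fluoride desilylation should remove the secondary TBS ether without touching the tertiary acetate, the vinylogous ester or the base-sensitive cyclobutenone.

Step 10
Reactants: 20 1-[(4S)-4-hydroxy-7-methyl-3-methylideneocta-1,6-dien-2-yl]-2-isopropoxy-3-methyl-4-oxocyclobut-2-en-1-yl acetate; 21 angelic acid [(2Z)-2-methylbut-2-enoic acid]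
Product: 23 (4S)-2-(1-acetoxy-2-isopropoxy-3-methyl-4-oxocyclobut-2-en-1-yl)-7-methyl-3-methylideneocta-1,6-dien-4-yl (2Z)-2-methylbut-2-enoate (both epimers at the ring carbon), via mixed anhydride 22 (not isolated)
Conditions: 21, 2,4,6-trichlorobenzoyl chloride, Et3N, toluene, rt; then 20, 45 °C
Reagents that add atoms: none
Why: In this Yamaguchi-type mixed-anhydride esterification run without DMAP the alcohol should attack the unhindered angeloyl carbonyl of 22, the absence of a nucleophilic catalyst preserves the Z-alkene, the temperature stays below the ring-opening threshold of the cyclobutenone, and the C8–O bond is not broken so the configuration is kept.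

Step 11
Reactants: 23 (4S)-2-(1-acetoxy-2-isopropoxy-3-methyl-4-oxocyclobut-2-en-1-yl)-7-methyl-3-methylideneocta-1,6-dien-4-yl (2Z)-2-methylbut-2-enoate
Product: 26 (3S)-2-(2-acetoxy-5-hydroxy-3-isopropoxy-4-methylphenyl)-6-methylhepta-1,5-dien-3-yl (2Z)-2-methylbut-2-enoate, via dienylketene 24 (not isolated), via cyclohexadienone 25 (not isolated)
Conditions: toluene (0.01 M, degassed), 110 °C, argon
Reagents that add atoms: none
Why: Heat opens the cyclobutenone by conrotatory 4π electrocyclic cleavage of the bond between the carbonyl carbon and the acetate-bearing carbon to give the (Z)-dienylketene 24, whose ketene carbon then bonds to the terminal CH2 of the ring-attached vinyl group in a thermal disrotatory 6π electrocyclisation that closes the six-membered carbocycle (the C5–C6 bond) as cyclohexadienone 25, and tautomerisation gives phenol 26. This is the Moore rearrangement of 4-alkenyl-4-oxycyclobutenones in its O-acyl form, so the acetate placed on the tertiary oxygen ends on C2 while the ketene oxygen becomes the free C5 hydroxyl. No stereocentre is created: the acetate-bearing ring carbon becomes sp2, both epimers of 23 converge, and C8 and the angelate geometry are spectators. The step needs torquoselectivity, with the acetoxy group rotating outward so that the dienyl group lies cis to the ketene; the oxygen donor on that carbon should secure this, and a ketene of the wrong geometry can only re-close to the cyclobutenone and be recycled. It also needs periselectivity, which geometry supplies: only the vinyl group bonded directly to the former ring carbon can reach the ketene carbon through a six-membered transition state, the outer methylidene being cross-conjugated and out of reach. High dilution and exclusion of acid, base and oxygen should keep the diene, the allylic ester and the new hydroquinone monoacetate intact.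

Step 12
Reactants: 26 (3S)-2-(2-acetoxy-5-hydroxy-3-isopropoxy-4-methylphenyl)-6-methylhepta-1,5-dien-3-yl (2Z)-2-methylbut-2-enoate
Product: 28 (3S)-2-(2-acetoxy-3,5-dihydroxy-4-methylphenyl)-6-methylhepta-1,5-dien-3-yl (2Z)-2-methylbut-2-enoate (CNP0147405.1), via bis(dichloroboryl) ether 27 (not isolated)
Conditions: BCl3 (3 equiv), CH2Cl2, −78 °C; pH 7 phosphate buffer (NaH2PO4/Na2HPO4)
Reagents that add atoms: none
Why: Lewis-acid dealkylation of an aryl isopropyl ether by BCl3 (chloride attack on the boron-complexed secondary ether) should be easy here because the C3 ether is twisted out of conjugation by two ortho substituents, the esters and alkenes should survive at −78 °C, and a neutral quench avoids acetyl migration between the C2 and C3 oxygens.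

**Compound list**

1 | 1,4-dichlorobut-2-yne | ClCC#CCCl | starting material
2 | 4-chloro-3-(trimethylstannyl)buta-1,2-diene | C=C=C(CCl)[Sn](C)(C)C | intermediate (not isolated)
3 | 2,3-bis(trimethylstannyl)buta-1,3-diene | C=C([Sn](C)(C)C)C(=C)[Sn](C)(C)C | intermediate
4 | 4-methylpent-3-en-1-ol | CC(C)=CCCO | starting material
5 | 4-methylpent-3-enal | CC(C)=CCC=O | intermediate
6 | [3-(trimethylstannyl)buta-1,3-dien-2-yl]lithium | [Li]C(=C)C(=C)[Sn](C)(C)C | intermediate (not isolated)
7 | lithium rac-7-methyl-3-methylidene-2-(trimethylstannyl)octa-1,6-dien-4-olate | [Li+].[O-]C(CC=C(C)C)C(=C)C(=C)[Sn](C)(C)C | intermediate (not isolated)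
8 | rac-7-methyl-3-methylidene-2-(trimethylstannyl)octa-1,6-dien-4-ol | C=C([Sn](C)(C)C)C(=C)C(O)CC=C(C)C | intermediate
9 | 7-methyl-3-methylidene-2-(trimethylstannyl)octa-1,6-dien-4-one | C=C([Sn](C)(C)C)C(=C)C(=O)CC=C(C)C | intermediate
10 | 2-{[(4S)-7-methyl-3-methylidene-2-(trimethylstannyl)octa-1,6-dien-4-yl]oxy}-1,3,2-benzodioxaborole | C=C([Sn](C)(C)C)C(=C)[C@H](CC=C(C)C)OB1Oc2ccccc2O1 | intermediate (not isolated)
11 | (4S)-7-methyl-3-methylidene-2-(trimethylstannyl)octa-1,6-dien-4-ol | C=C([Sn](C)(C)C)C(=C)[C@H](CC=C(C)C)O | intermediate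
12 | tert-butyl(dimethyl){[(4S)-7-methyl-3-methylidene-2-(trimethylstannyl)octa-1,6-dien-4-yl]oxy}silane | C=C([Sn](C)(C)C)C(=C)[C@H](CC=C(C)C)O[Si](C)(C)C(C)(C)C | intermediate
13 | diisopropyl squarate (3,4-diisopropoxycyclobut-3-ene-1,2-dione) | CC(C)OC1=C(OC(C)C)C(=O)C1=O | starting material
14 | lithium 2,3-diisopropoxy-1-methyl-4-oxocyclobut-2-en-1-olate | [Li+].[O-]C1(C)C(OC(C)C)=C(OC(C)C)C1=O | intermediate (not isolated)
15 | 2,3-diisopropoxy-1-methyl-4-oxocyclobut-2-en-1-yl trifluoroacetate | CC1(OC(=O)C(F)(F)F)C(OC(C)C)=C(OC(C)C)C1=O | intermediate (not isolated)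
16 | 3-isopropoxy-4-methylcyclobut-3-ene-1,2-dione | CC1=C(OC(C)C)C(=O)C1=O | intermediate
17 | [(4S)-4-{[tert-butyl(dimethyl)silyl]oxy}-7-methyl-3-methylideneocta-1,6-dien-2-yl]lithium | [Li]C(=C)C(=C)[C@H](CC=C(C)C)O[Si](C)(C)C(C)(C)C | intermediate (not isolated)
18 | lithium 1-[(4S)-4-{[tert-butyl(dimethyl)silyl]oxy}-7-methyl-3-methylideneocta-1,6-dien-2-yl]-2-isopropoxy-3-methyl-4-oxocyclobut-2-en-1-olate | [Li+].[O-]C1(C(=C)C(=C)[C@H](CC=C(C)C)O[Si](C)(C)C(C)(C)C)C(OC(C)C)=C(C)C1=O | intermediate (not isolated)
19 | 1-[(4S)-4-{[tert-butyl(dimethyl)silyl]oxy}-7-methyl-3-methylideneocta-1,6-dien-2-yl]-2-isopropoxy-3-methyl-4-oxocyclobut-2-en-1-yl acetate (both ring epimers) | CC(C)OC1=C(C)C(=O)C1(OC(C)=O)C(=C)C(=C)[C@H](CC=C(C)C)O[Si](C)(C)C(C)(C)C | intermediate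
20 | 1-[(4S)-4-hydroxy-7-methyl-3-methylideneocta-1,6-dien-2-yl]-2-isopropoxy-3-methyl-4-oxocyclobut-2-en-1-yl acetate (both ring epimers) | CC(C)OC1=C(C)C(=O)C1(OC(C)=O)C(=C)C(=C)[C@H](CC=C(C)C)O | intermediate
21 | angelic acid, (2Z)-2-methylbut-2-enoic acid | C/C=C(/C)C(=O)O | starting material
22 | (2Z)-2-methylbut-2-enoic 2,4,6-trichlorobenzoic anhydride | C/C=C(/C)C(=O)OC(=O)c1c(Cl)cc(Cl)cc1Cl | intermediate (not isolated)
23 | (4S)-2-(1-acetoxy-2-isopropoxy-3-methyl-4-oxocyclobut-2-en-1-yl)-7-methyl-3-methylideneocta-1,6-dien-4-yl (2Z)-2-methylbut-2-enoate (both ring epimers) | CC(C)OC1=C(C)C(=O)C1(OC(C)=O)C(=C)C(=C)[C@H](CC=C(C)C)OC(=O)/C(C)=C\C | intermediate (key-step precursor)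
24 | (4S)-2-[(1Z)-1-acetoxy-2-isopropoxy-3-methyl-4-oxobuta-1,3-dien-1-yl]-7-methyl-3-methylideneocta-1,6-dien-4-yl (2Z)-2-methylbut-2-enoate | O=C=C(C)/C(OC(C)C)=C(OC(C)=O)\C(=C)C(=C)[C@H](CC=C(C)C)OC(=O)/C(C)=C\C | intermediate (not isolated)
25 | (3S)-2-(2-acetoxy-3-isopropoxy-4-methyl-5-oxocyclohexa-1,3-dien-1-yl)-6-methylhepta-1,5-dien-3-yl (2Z)-2-methylbut-2-enoate | O=C1CC(C(=C)[C@H](CC=C(C)C)OC(=O)/C(C)=C\C)=C(OC(C)=O)C(OC(C)C)=C1C | intermediate (not isolated)
26 | (3S)-2-(2-acetoxy-5-hydroxy-3-isopropoxy-4-methylphenyl)-6-methylhepta-1,5-dien-3-yl (2Z)-2-methylbut-2-enoate | C=C(c1cc(O)c(C)c(OC(C)C)c1OC(C)=O)[C@H](CC=C(C)C)OC(=O)/C(C)=C\C | intermediate (key-step product)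
27 | (3S)-2-{2-acetoxy-3,5-bis[(dichloroboryl)oxy]-4-methylphenyl}-6-methylhepta-1,5-dien-3-yl (2Z)-2-methylbut-2-enoate | C=C(c1cc(OB(Cl)Cl)c(C)c(OB(Cl)Cl)c1OC(C)=O)[C@H](CC=C(C)C)OC(=O)/C(C)=C\C | intermediate (not isolated)
28 | (3S)-2-(2-acetoxy-3,5-dihydroxy-4-methylphenyl)-6-methylhepta-1,5-dien-3-yl (2Z)-2-methylbut-2-enoate | C=C(c1cc(O)c(C)c(O)c1OC(C)=O)[C@H](CC=C(C)C)OC(=O)/C(C)=C\C | target

**Totals**

Total step count: 12. Longest linear sequence: 10 steps (steps 1, 3, 4, 5, 6, 8, 9, 10, 11, 12 from 1,4-dichlorobut-2-yne; the same length from 4-methylpent-3-en-1-ol through step 2).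

**Steps most likely to fail**

Step 11. The ring may open with the acetoxy group turned inward, followed by acyl transfer onto the ketene instead of re-closure, or the diene may be lost by thermal oligomerisation before the ring closes. The fallback runs the ring expansion in its best-documented 4-hydroxy form and places the acetate afterwards. It sets out from 12 and 16: the alkoxide 18 of step 8 is quenched with water in place of Ac2O to give the 4-hydroxycyclobutenone F1. Buffered HF·pyridine gives the diol F2. The mixed-anhydride esterification of step 10 takes only the secondary hydroxyl and gives the hydroxy angelate F3. Heating F3 in degassed toluene under argon gives the hydroquinone F4, which is acetylated in the same flask (Ac2O, pyridine, DMAP) to the diacetate F5. Aminolysis with one equivalent of pyrrolidine in CH2Cl2 at low temperature should remove the C5 acetate (one ortho hydrogen) in preference to the C2 acetate, which is flanked by the isopropoxy group and the branched side chain. The route is rejoined at 26.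

Step 10. The angeloyl unit may isomerise from Z to E during acyl activation, or the cyclobutenone may suffer slow ring opening or base-induced degradation if the esterification is sluggish. The fallback builds the Z-alkene on the substrate instead of transferring it. It sets out from 20: carbodiimide esterification at 0 °C with 2-[bis(2,2,2-trifluoroethoxy)phosphoryl]propanoic acid gives the phosphonate ester F6. Still–Gennari olefination with acetaldehyde (KN(SiMe3)2, 18-crown-6, THF, −78 °C) should then form the Z-trisubstituted enoate under kinetic control. The route is rejoined at 23.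

Step 12. The allylic ester may ionise under the Lewis acid, HCl may add to the trisubstituted alkene, the acetyl group may migrate between the C2 and C3 oxygens during quench, or the ether may not cleave at a temperature the rest of the molecule tolerates. The fallback replaces the isopropyl ether by a tert-butyl ether that leaves by E1 loss of an alkene under mild protic acid. It sets out from 12, with commercial di-tert-butyl squarate (CC(C)(C)OC1=C(OC(C)(C)C)C(=O)C1=O) in place of 13. MeLi addition and trifluoroacetic anhydride work-up give 3-tert-butoxy-4-methylcyclobut-3-ene-1,2-dione F7. The dienyllithium 17 is added and the alkoxide acetylated to give the tert-butoxy acetoxycyclobutenone F8. Buffered HF·pyridine gives the alcohol F9, mixed-anhydride angeloylation gives the angelate F10, and heating in toluene gives the tert-butyl aryl ether F11. Brief treatment with CF3CO2H in CH2Cl2 at 0 °C, with anisole as cation trap, then frees the C3 hydroxyl. The route is rejoined at the target 28.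

**Further compounds**

F1 | step 11 | 4-[(4S)-4-{[tert-butyl(dimethyl)silyl]oxy}-7-methyl-3-methylideneocta-1,6-dien-2-yl]-4-hydroxy-3-isopropoxy-2-methylcyclobut-2-en-1-one | CC(C)OC1=C(C)C(=O)C1(O)C(=C)C(=C)[C@H](CC=C(C)C)O[Si](C)(C)C(C)(C)C
F2 | step 11 | 4-hydroxy-4-[(4S)-4-hydroxy-7-methyl-3-methylideneocta-1,6-dien-2-yl]-3-isopropoxy-2-methylcyclobut-2-en-1-one | CC(C)OC1=C(C)C(=O)C1(O)C(=C)C(=C)[C@H](CC=C(C)C)O
F3 | step 11 | (4S)-2-(1-hydroxy-2-isopropoxy-3-methyl-4-oxocyclobut-2-en-1-yl)-7-methyl-3-methylideneocta-1,6-dien-4-yl (2Z)-2-methylbut-2-enoate | CC(C)OC1=C(C)C(=O)C1(O)C(=C)C(=C)[C@H](CC=C(C)C)OC(=O)/C(C)=C\C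
F4 | step 11 | (3S)-2-(2,5-dihydroxy-3-isopropoxy-4-methylphenyl)-6-methylhepta-1,5-dien-3-yl (2Z)-2-methylbut-2-enoate | C=C(c1cc(O)c(C)c(OC(C)C)c1O)[C@H](CC=C(C)C)OC(=O)/C(C)=C\C
F5 | step 11 | (3S)-2-(2,5-diacetoxy-3-isopropoxy-4-methylphenyl)-6-methylhepta-1,5-dien-3-yl (2Z)-2-methylbut-2-enoate | C=C(c1cc(OC(C)=O)c(C)c(OC(C)C)c1OC(C)=O)[C@H](CC=C(C)C)OC(=O)/C(C)=C\C
F6 | step 10 | (4S)-2-(1-acetoxy-2-isopropoxy-3-methyl-4-oxocyclobut-2-en-1-yl)-7-methyl-3-methylideneocta-1,6-dien-4-yl 2-[bis(2,2,2-trifluoroethoxy)phosphoryl]propanoate | CC(C)OC1=C(C)C(=O)C1(OC(C)=O)C(=C)C(=C)[C@H](CC=C(C)C)OC(=O)C(C)P(=O)(OCC(F)(F)F)OCC(F)(F)F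
F7 | step 12 | 3-tert-butoxy-4-methylcyclobut-3-ene-1,2-dione | CC1=C(OC(C)(C)C)C(=O)C1=O
F8 | step 12 | 2-tert-butoxy-1-[(4S)-4-{[tert-butyl(dimethyl)silyl]oxy}-7-methyl-3-methylideneocta-1,6-dien-2-yl]-3-methyl-4-oxocyclobut-2-en-1-yl acetate | CC(C)(C)OC1=C(C)C(=O)C1(OC(C)=O)C(=C)C(=C)[C@H](CC=C(C)C)O[Si](C)(C)C(C)(C)C
F9 | step 12 | 2-tert-butoxy-1-[(4S)-4-hydroxy-7-methyl-3-methylideneocta-1,6-dien-2-yl]-3-methyl-4-oxocyclobut-2-en-1-yl acetate | CC(C)(C)OC1=C(C)C(=O)C1(OC(C)=O)C(=C)C(=C)[C@H](CC=C(C)C)O
F10 | step 12 | (4S)-2-(1-acetoxy-2-tert-butoxy-3-methyl-4-oxocyclobut-2-en-1-yl)-7-methyl-3-methylideneocta-1,6-dien-4-yl (2Z)-2-methylbut-2-enoate | CC(C)(C)OC1=C(C)C(=O)C1(OC(C)=O)C(=C)C(=C)[C@H](CC=C(C)C)OC(=O)/C(C)=C\C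
F11 | step 12 | (3S)-2-(2-acetoxy-3-tert-butoxy-5-hydroxy-4-methylphenyl)-6-methylhepta-1,5-dien-3-yl (2Z)-2-methylbut-2-enoate | C=C(c1cc(O)c(C)c(OC(C)(C)C)c1OC(C)=O)[C@H](CC=C(C)C)OC(=O)/C(C)=C\C
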